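Everything rests on closing the ten-membered carbocycle last, between C9 and C10 (germacrane numbering). C10 is the α-carbon of the 3(2H)-furanone ring (O–C10–C1–C2–C3), so it is available as the carbon of a planar furan-3-olate, and C9 is a CH2 next to oxygenated C8, i.e. the terminal carbon of a C8–C9 epoxide. In one base-mediated operation a chloromethyl 8,12-lactone shifts to the 6,12-lactone, the freed O8 closes the epoxide and C10 opens it at C9, which sets the quaternary centre and unveils the C8 hydroxyl. The precursor is the Barbier adduct of a furanone enal and an epichlorohydrin-derived bromobutenolide, whose single stereocentre controls C6 and C7.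

Key step: step 11

Remarks on the chemistry:
- Germacrane numbering is used throughout: C1–C10 ring, C11–C13 lactone carbons, C14 methyl, C15 CH2OAc.
- C10 is deliberately left uncontrolled up to step 11 (5 is used racemic). It is planar in the reacting furan-3-olate, so both epimers converge.
- C11 of the selenides is an epimer mixture and is erased in step 13.

Step 1
Reactants: 1 but-2-yne-1,4-diol
Product: 2 4-hydroxybut-2-yn-1-yl acetate
Conditions: Ac2O (1.0 equiv), Et3N, DMAP (cat.), CH2Cl2, 0 °C
Reagents that add atoms: acetic anhydride, CC(=O)OC(C)=O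
Why: Statistical DMAP-catalysed mono-acylation of a symmetrical diol installs the C15 acetate of the target at the outset; diacetate and recovered diol are separable and no stereocentre is involved.

Step 2
Reactants: 2 4-hydroxybut-2-yn-1-yl acetate
Product: 3 4-oxobut-2-yn-1-yl acetate
Conditions: MnO2 (activated, excess), CH2Cl2, 25 °C
Reagents that add atoms: none
Why: MnO2 oxidation of a propargylic primary alcohol stops at the ynal and leaves the acetate untouched.

Step 3
Reactants: 3 4-oxobut-2-yn-1-yl acetate
Product: 4 (2Z)-2-iodo-4-oxobut-2-en-1-yl acetate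
Conditions: NaI, AcOH, 25 °C
Reagents that add atoms: sodium iodide, [Na+].[I-]
Why: Conjugate hydroiodination of an electron-poor alkyne: iodide adds to the β-carbon (C4) and the allenolate is protonated anti, giving the kinetic Z β-iodoenal with iodine cis to the formyl carbon C6, the geometry needed for C4=C5.

Step 4
Reactants: 4 (2Z)-2-iodo-4-oxobut-2-en-1-yl acetate; 5 but-3-yn-2-ol (racemic)
Product: 6 (2Z)-6-hydroxy-3-oxo-2-(2-oxoethylidene)hept-4-yn-1-yl acetate
Conditions: PdCl2(PPh3)2 (5 mol %), iPr2NEt, THF, CO (10 bar), 25 °C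
Reagents that add atoms: carbon monoxide, [C-]#[O+]
Why: Copper-free carbonylative Sonogashira coupling: oxidative addition of zerovalent palladium into the vinyl C–I bond (alkene geometry retained), CO insertion and alkynylation of the acyl–palladium species give the γ-hydroxy ynone, with CO pressure and the absence of copper favouring insertion over direct coupling.

Step 5
Reactants: 6 (2Z)-6-hydroxy-3-oxo-2-(2-oxoethylidene)hept-4-yn-1-yl acetate
Product: 7 (2Z)-2-(5-methyl-4-oxo-4,5-dihydrofuran-2-yl)-4-oxobut-2-en-1-yl acetate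
Conditions: (4-CF3C6H4)3PAuCl (5 mol %), AgOTf (5 mol %), toluene, 25 °C
Reagents that add atoms: none
Why: Gold-catalysed cycloisomerisation of a γ-hydroxy ynone to a 3(2H)-furanone (net oxygen transfer to the alkyne carbon next to the carbinol, which becomes the ring ketone C1, and closure of the hydroxyl oxygen onto the former ketone carbon C3); the Z enal and the acetate are spectators and C10 stays racemic.

Step 6
Reactants: 8 (R)-epichlorohydrin
Product: 9 (2R)-1-chlorobut-3-en-2-ol
Conditions: Me3S+ I− (3 equiv), n-BuLi (2.9 equiv), THF, −10 to 25 °C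
Reagents that add atoms: trimethylsulfonium iodide, C[S+](C)C.[I-]
Why: Sulfonium-ylide homologation of an epoxide to an allylic alcohol: dimethylsulfonium methylide opens the epoxide at its CH2 terminus and the sulfonium alkoxide loses Me2S by ylide-mediated syn elimination, so the C–O stereocentre (the future C8) is never touched and stays R.

Step 7
Reactants: 9 (2R)-1-chlorobut-3-en-2-ol; 10 2-(bromomethyl)prop-2-enoic acid
Product: 11 (2R)-1-chlorobut-3-en-2-yl 2-(bromomethyl)prop-2-enoate
Conditions: DCC, DMAP (5 mol %), CH2Cl2, 0 °C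
Reagents that add atoms: none
Why: Steglich esterification forms the acyl–oxygen bond, so C8 keeps its configuration, and low temperature with little DMAP spares the allylic bromide.

Step 8
Reactants: 11 (2R)-1-chlorobut-3-en-2-yl 2-(bromomethyl)prop-2-enoate
Product: 12 (5R)-3-(bromomethyl)-5-(chloromethyl)furan-2(5H)-one
Conditions: second-generation Grubbs catalyst, RuCl2(=CHPh)(PCy3)(H2IMes) (5 mol %), CH2Cl2 (10 mM), 40 °C
Reagents that add atoms: none
Why: Ring-closing metathesis between the vinyl group and the 1,1-disubstituted acrylate closes the five-membered butenolide with loss of ethene and does not touch C8.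

Step 9
Reactants: 7 (2Z)-2-(5-methyl-4-oxo-4,5-dihydrofuran-2-yl)-4-oxobut-2-en-1-yl acetate; 12 (5R)-3-(bromomethyl)-5-(chloromethyl)furan-2(5H)-one
Product: 13 (2Z,4R)-4-[(2R,3S)-2-(chloromethyl)-4-methylidene-5-oxooxolan-3-yl]-4-hydroxy-2-(5-methyl-4-oxo-4,5-dihydrofuran-2-yl)but-2-en-1-yl acetate
Conditions: Zn dust, THF/saturated aqueous NH4Cl, 0 °C
Reagents that add atoms: none
Why: Barbier allylation: the allylzinc formed at C13 adds through its γ-carbon C7 to the aldehyde in a six-membered chair (Zimmerman–Traxler) transition state, C7 being attacked anti to the CH2Cl group on C8 and the ring-locked E-type allyl metal (C8 trans to C13 on C11=C7) with the aldehyde substituent equatorial giving the anti C6/C7 relationship, so the one centre C8 sets C6 and C7 as drawn.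

Step 10
Reactants: 13 (2Z,4R)-4-[(2R,3S)-2-(chloromethyl)-4-methylidene-5-oxooxolan-3-yl]-4-hydroxy-2-(5-methyl-4-oxo-4,5-dihydrofuran-2-yl)but-2-en-1-yl acetate
Product: 14 (2Z,4R)-4-[(2R,3S)-2-(chloromethyl)-5-oxo-4-[(phenylselanyl)methyl]oxolan-3-yl]-4-hydroxy-2-(5-methyl-4-oxo-4,5-dihydrofuran-2-yl)but-2-en-1-yl acetate
Conditions: PhSeH (1.05 equiv), Et3N (10 mol %), CH2Cl2, −20 °C
Reagents that add atoms: benzeneselenol, [SeH]c1ccccc1
Why: Michael addition of the soft selenolate to the exocyclic methylene lactone, the most reactive acceptor, masks C11=C13 against enolate attack in step 11; C11 forms as an epimer mixture that is removed again in step 13.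

Step 11
Reactants: 14 (2Z,4R)-4-[(2R,3S)-2-(chloromethyl)-5-oxo-4-[(phenylselanyl)methyl]oxolan-3-yl]-4-hydroxy-2-(5-methyl-4-oxo-4,5-dihydrofuran-2-yl)but-2-en-1-yl acetate
Product: 17 (6R,7R,8S,10R)-15-acetoxy-8-hydroxy-1-oxo-13-(phenylselanyl)-3,10-epoxygermacra-2,4Z-dien-12,6-olide, via 6,12-lactone chlorohydrin 15 (not isolated), via epoxide 16 (not isolated)
Conditions: Cs2CO3 (3 equiv), DMF (2 mM), 60 °C; AcOH quench
Reagents that add atoms: none
Why: Carbonate forms the furan-3-olate (C10 planar) and, in equilibrium, the C6 alkoxide, which adds to the lactone carbonyl C12 so that the γ-lactone moves from O8 to O6 (5-exo-trig acyl transfer, trans 6,12-lactone 15), whereupon the freed O8 alkoxide displaces chloride at C9 (3-exo-tet) to give epoxide 16 and makes the lactone shift irreversible. The furan-3-olate carbon C10 then opens the epoxide in an SN2 reaction at its terminal carbon C9, which closes the ten-membered carbocycle (and with it the nine-membered oxacycle of the 11-oxabicyclo[6.2.1]undecane core) in the endo mode of epoxide opening and leaves O8 as the free C8 hydroxyl. The closest known reaction types are halohydrin-to-epoxide closure after acyl migration, C2-alkylation of 2-alkyl-3(2H)-furanone enolates and macrocyclising epoxide opening by stabilised carbanions. C6, C7 and C8 are not touched (attack at C9 retains C8), and the only new stereocentre, C10, is set by the tether: C9 can reach only the face of the planar furanolate over which the Z-C4=C5–C6–C7–C8 chain is held by the trans-lactone, and the conformer with H8 turned into the ring and the C8–O bond outward should lead to 10R. The step needs C- over O-alkylation (the O-alkylated product would be a meta-bridged furan, too strained to form), attack at primary C9 rather than secondary C8, ring closure rather than oligomerisation (high dilution) and no conjugate addition to the lactone (the methylene is masked as the selenide). Both C10 epimers of 14 converge because C10 is planar in the nucleophile.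

Step 12
Reactants: 17 (6R,7R,8S,10R)-15-acetoxy-8-hydroxy-1-oxo-13-(phenylselanyl)-3,10-epoxygermacra-2,4Z-dien-12,6-olide
Product: 18 (6R,7R,8S,10R)-15-acetoxy-8-(methacryloyloxy)-1-oxo-13-(phenylselanyl)-3,10-epoxygermacra-2,4Z-dien-12,6-olide
Conditions: methacrylic anhydride, Et3N, DMAP, CH2Cl2, 0 to 25 °C
Reagents that add atoms: methacrylic anhydride, C=C(C)C(=O)OC(=O)C(C)=C
Why: DMAP-catalysed acylation of the only free hydroxyl (C8) takes place at oxygen without touching the stereocentre, and the ester removes any possibility of lactone migration back to O8.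

Step 13
Reactants: 18 (6R,7R,8S,10R)-15-acetoxy-8-(methacryloyloxy)-1-oxo-13-(phenylselanyl)-3,10-epoxygermacra-2,4Z-dien-12,6-olide
Product: 20 (6R,7R,8S,10R)-15-acetoxy-8-(methacryloyloxy)-1-oxo-3,10-epoxygermacra-2,4Z,11(13)-trien-12,6-olide (target), via selenoxide 19 (not isolated)
Conditions: H2O2 (30 %), pyridine, CH2Cl2, 0 to 25 °C
Reagents that add atoms: none
Why: Selenide oxidation and selenoxide syn-elimination (the only β-hydrogen is H11) regenerate the exocyclic C11=C13 methylene at room temperature without affecting the methacrylate, acetate or furanone, and no stereocentre of the target is touched.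

Compound list
1 | but-2-yne-1,4-diol | OCC#CCO | starting material
2 | 4-hydroxybut-2-yn-1-yl acetate | CC(=O)OCC#CCO | intermediate
3 | 4-oxobut-2-yn-1-yl acetate | CC(=O)OCC#CC=O | intermediate
4 | (2Z)-2-iodo-4-oxobut-2-en-1-yl acetate | CC(=O)OC/C(I)=C/C=O | intermediate
5 | but-3-yn-2-ol (racemic) | CC(O)C#C | starting material
6 | (2Z)-6-hydroxy-3-oxo-2-(2-oxoethylidene)hept-4-yn-1-yl acetate (racemic) | CC(O)C#CC(=O)/C(COC(C)=O)=C\C=O | intermediate
7 | (2Z)-2-(5-methyl-4-oxo-4,5-dihydrofuran-2-yl)-4-oxobut-2-en-1-yl acetate (racemic at C10) | CC1OC(=CC1=O)/C(COC(C)=O)=C\C=O | intermediate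
8 | (R)-epichlorohydrin, (2R)-2-(chloromethyl)oxirane | ClC[C@H]1CO1 | starting material
9 | (2R)-1-chlorobut-3-en-2-ol | O[C@@H](CCl)C=C | intermediate
10 | 2-(bromomethyl)prop-2-enoic acid | C=C(CBr)C(=O)O | starting material
11 | (2R)-1-chlorobut-3-en-2-yl 2-(bromomethyl)prop-2-enoate | C=C[C@H](CCl)OC(=O)C(=C)CBr | intermediate
12 | (5R)-3-(bromomethyl)-5-(chloromethyl)furan-2(5H)-one | O=C1O[C@@H](CCl)C=C1CBr | intermediate
13 | (2Z,4R)-4-[(2R,3S)-2-(chloromethyl)-4-methylidene-5-oxooxolan-3-yl]-4-hydroxy-2-(5-methyl-4-oxo-4,5-dihydrofuran-2-yl)but-2-en-1-yl acetate (8,12-lactone; C10 epimers) | CC1OC(=CC1=O)/C(COC(C)=O)=C\[C@@H](O)[C@H]2[C@H](CCl)OC(=O)C2=C | intermediate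
14 | (2Z,4R)-4-[(2R,3S)-2-(chloromethyl)-5-oxo-4-[(phenylselanyl)methyl]oxolan-3-yl]-4-hydroxy-2-(5-methyl-4-oxo-4,5-dihydrofuran-2-yl)but-2-en-1-yl acetate (C10 and C11 epimers) | CC1OC(=CC1=O)/C(COC(C)=O)=C\[C@@H](O)[C@H]2[C@H](CCl)OC(=O)C2C[Se]c3ccccc3 | intermediate
15 | (2Z)-3-[(2R,3R)-3-[(1R)-2-chloro-1-hydroxyethyl]-5-oxo-4-[(phenylselanyl)methyl]oxolan-2-yl]-2-(5-methyl-4-oxo-4,5-dihydrofuran-2-yl)prop-2-en-1-yl acetate (6,12-lactone chlorohydrin; formed in the flask in step 11) | CC1OC(=CC1=O)/C(COC(C)=O)=C\[C@H]2OC(=O)C(C[Se]c3ccccc3)[C@@H]2[C@@H](O)CCl | intermediate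
16 | (2Z)-3-[(2R,3S)-3-[(2R)-oxiran-2-yl]-5-oxo-4-[(phenylselanyl)methyl]oxolan-2-yl]-2-(5-methyl-4-oxo-4,5-dihydrofuran-2-yl)prop-2-en-1-yl acetate (epoxide; formed in the flask in step 11) | CC1OC(=CC1=O)/C(COC(C)=O)=C\[C@H]2OC(=O)C(C[Se]c3ccccc3)[C@@H]2[C@@H]4CO4 | intermediate
17 | (6R,7R,8S,10R)-15-acetoxy-8-hydroxy-1-oxo-13-(phenylselanyl)-3,10-epoxygermacra-2,4Z-dien-12,6-olide (C11 epimers) | O[C@H]1C[C@@]2(C)OC(=CC2=O)/C(COC(C)=O)=C\[C@H]2OC(=O)C(C[Se]c3ccccc3)[C@H]12 | intermediate
18 | (6R,7R,8S,10R)-15-acetoxy-8-(methacryloyloxy)-1-oxo-13-(phenylselanyl)-3,10-epoxygermacra-2,4Z-dien-12,6-olide (C11 epimers) | C=C(C)C(=O)O[C@H]1C[C@@]2(C)OC(=CC2=O)/C(COC(C)=O)=C\[C@H]2OC(=O)C(C[Se]c3ccccc3)[C@H]12 | intermediate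
19 | selenoxide of 18 (formed in the flask in step 13) | C=C(C)C(=O)O[C@H]1C[C@@]2(C)OC(=CC2=O)/C(COC(C)=O)=C\[C@H]2OC(=O)C(C[Se](=O)c3ccccc3)[C@H]12 | intermediate
20 | (6R,7R,8S,10R)-15-acetoxy-8-(methacryloyloxy)-1-oxo-3,10-epoxygermacra-2,4Z,11(13)-trien-12,6-olide (CNP0179932.1) | C=C(C)C(=O)O[C@H]1C[C@@]2(C)OC(=CC2=O)/C(COC(C)=O)=C\[C@H]2OC(=O)C(=C)[C@H]12 | target

Total step count: 13.
Longest linear sequence: 10 steps (steps 1–5 and 9–13); steps 6–8 form the second branch.

Steps most likely to fail

1. Step 11 (key step). The epoxide opening by the weakly basic furan-3-olate may be too slow, which would let oligomerisation or loss of phenylselenolate from the masked lactone compete. C9 may also add to the wrong face of C10, or the lactone may migrate back to O8 in the product alkoxide. Fallback, from 14 back to 17: 14 is treated with K2CO3 in MeCN at 25 °C only until epoxide 16 has formed, and 16 is isolated. LiI/AcOH in THF opens it at C9 to the iodohydrin F1, and TESCl/imidazole gives the triethylsilyl ether F2. Cs2CO3 in DMF at 25 °C and high dilution then alkylates the furan-3-olate with the primary iodide, a far better electrophile, to give the macrocyclic silyl ether F3, in which the silyl group also blocks lactone migration. HF·pyridine removes the silyl group and returns 17.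

2. Step 9. The closed transition state may be lost through open or equilibrating allylzinc species, eroding the anti C6/C7 relationship, or zinc may reduce the doubly activated enal. Fallback, from 12 back to 13: palladium-catalysed borylation of the allylic bromide (B2pin2, Pd2(dba)3, DMSO, 40 °C) gives the isolable allylboronate F4. Its Sc(OTf)3-catalysed allylboration of 7 in toluene at 0 °C, which must pass through the six-membered chair and involves no reducing metal, gives 13 after aqueous work-up.

3. Step 4. Direct alkynylation without CO may outrun CO insertion at the electron-poor vinyl–palladium intermediate, or the amine may decompose the doubly activated ynone. Fallback, from 4 back to 7, in which the ketone carbon C1 comes from an aldehyde instead of CO: commercial (S)-2-[(tert-butyldimethylsilyl)oxy]propanal and ethynylmagnesium bromide give the propargylic alcohol F5. Ordinary Sonogashira coupling of F5 with 4 (PdCl2(PPh3)2, CuI, Et3N, THF) gives the enynol F6, and Dess–Martin oxidation gives the ynone F7. HF·pyridine frees the C10 hydroxyl to give the hydroxy ynone F8, and (Ph3P)AuCl/AgOTf-catalysed 5-endo-dig oxa-cyclisation gives 7, here enriched in one C10 enantiomer, which is of no consequence.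

Further compounds
F1 | step 11 | (2Z)-3-[(2R,3R)-3-[(1R)-1-hydroxy-2-iodoethyl]-5-oxo-4-[(phenylselanyl)methyl]oxolan-2-yl]-2-(5-methyl-4-oxo-4,5-dihydrofuran-2-yl)prop-2-en-1-yl acetate (iodohydrin) | CC1OC(=CC1=O)/C(COC(C)=O)=C\[C@H]2OC(=O)C(C[Se]c3ccccc3)[C@@H]2[C@@H](O)CI
F2 | step 11 | 8-O-triethylsilyl ether of F1 | CC1OC(=CC1=O)/C(COC(C)=O)=C\[C@H]2OC(=O)C(C[Se]c3ccccc3)[C@@H]2[C@@H](O[Si](CC)(CC)CC)CI
F3 | step 11 | 8-O-triethylsilyl ether of 17 | CC[Si](CC)(CC)O[C@H]1C[C@@]2(C)OC(=CC2=O)/C(COC(C)=O)=C\[C@H]2OC(=O)C(C[Se]c3ccccc3)[C@H]12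
F4 | step 9 | (5R)-5-(chloromethyl)-3-[(4,4,5,5-tetramethyl-1,3,2-dioxaborolan-2-yl)methyl]furan-2(5H)-one | O=C1O[C@@H](CCl)C=C1CB2OC(C)(C)C(C)(C)O2
F5 | step 4 | (4S)-4-[(tert-butyldimethylsilyl)oxy]pent-1-yn-3-ol (C3 epimers) | C#CC(O)[C@H](C)O[Si](C)(C)C(C)(C)C
F6 | step 4 | (2E)-2-[(4S)-4-[(tert-butyldimethylsilyl)oxy]-3-hydroxypent-1-yn-1-yl]-4-oxobut-2-en-1-yl acetate | CC(=O)OC/C(C#CC(O)[C@H](C)O[Si](C)(C)C(C)(C)C)=C/C=O
F7 | step 4 | (2E)-2-[(4S)-4-[(tert-butyldimethylsilyl)oxy]-3-oxopent-1-yn-1-yl]-4-oxobut-2-en-1-yl acetate | CC(=O)OC/C(C#CC(=O)[C@H](C)O[Si](C)(C)C(C)(C)C)=C/C=O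
F8 | step 4 | (2E)-2-[(4S)-4-hydroxy-3-oxopent-1-yn-1-yl]-4-oxobut-2-en-1-yl acetate | CC(=O)OC/C(C#CC(=O)[C@H](C)O)=C/C=O
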